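The numbers in the tables were generated by integration for an exercise, and the scatter is random.

The triple product turns into its isomer and back, so each set-up can be judged by how far that pair has drifted towards equal shares.

| flask | substrate | coupling partner | remark | time |
|---|---|---|---|---|
| Tuesday's | 0.0050 M | 1.5 equiv | run made earlier |  |
| Sunday's | 0.0050 M | 2.2 equiv | run made earlier |  |
| eta | 0.0050 M | 1.50 equiv | everything together in a closed stirred flask, run for 4.0 min | 4.0 min |
| beta | 0.0050 M | 1.50 equiv | one stirred flow tank at steady state, fed with the mixture as stated, mean residence time 12.0 min |  |
| delta | 0.0050 M | 1.50 equiv (fed, over 3.20 min) | a stirred flask in which coupling partner is dosed at a steady rate over 3.20 min without added volume, worked up at 4.0 min | 4.0 min |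
| zeta | 0.0050 M | 1.50 equiv | a single well-mixed tank run continuously and read at steady state, 4.0 min in it on average |  |

- Tuesday's (time / min: triple product / %, isomer of the product / %): 0.200: 0, 0.2; 0.333: 0.3, 0; 0.500: 0.2, 0.1; 0.833: 2.1, 0.4; 1.33: 3.4, 0.4; 2.50: 6.6, 1.9
- Sunday's (time / s: triple product / %, isomer of the product / %): 10.0: 0.5, 0; 15.0: 0.2, 0; 25.0: 0.9, 0.5; 40.0: 3.2, 0; 50.0: 4.8, 0.7

(each reading ± 0.3 percentage points)

- the stated concentrations are those of everything mixed, before any reaction; amounts are the same in each set-up
- what may be going on: triple product <-> isomer of the product; coupling partner + mono adduct -> bis adduct; substrate + coupling partner -> mono adduct; coupling partner + bis adduct <-> triple product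
- the feed brings no volume worth counting
- the earlier runs were made in a closed, stirred flask

* the set-up with the highest share of triple product in all that became triple product or isomer of the product, at the outlet or at the end ("none" if the first two lie within 2 percentage points) (eta / beta / delta / zeta / none)
* share of triple product in all that became triple product or isomer of the product, at the outlet or at the end, eta
* share of triple product in all that became triple product or isomer of the product, at the outlet or at the end, beta
* share of triple product in all that became triple product or isomer of the product, at the outlet or at the end, delta
* share of triple product in all that became triple product or isomer of the product, at the outlet or at the end, zeta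

The fastest rung is the lag of the chain that builds the triple product. On Tuesday it reads 0.2 % at 0.500 min, within the scatter, and 2.1 % at 0.833 min. Sunday's flask, with more coupling partner, holds 4.8 % at 50.0 s, which is more product at an earlier time than Tuesday's 3.4 % at 1.33 min, so birth follows the partner.

The next rung is the isomerisation. Tuesday's isomer, 1.9 % at 2.50 min, is still small against the triple product. Dividing it by the triangle under the triple-product curve from 0.500 min gives a forward constant k of 0.288 /min, a reading with its scatter. The readings cannot show the way back, so this reckoning assumes the symmetric case, with the way back as fast as the way forward. Let m, the memory, be triple product minus isomer over their sum. It is one at birth and zero at equal shares, and it falls by a factor e in the memory time θ = one over twice k, 1.74 min (the relaxation time of the pair). That is longer than the lag and shorter than the run.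

The share s is (one plus m) over two. In eta, birth spread evenly over a span a gives m = (one minus e^(−a/θ)) over a/θ, with a = 4.0 min, so s is 69.5 %. In delta the partner arrives on average at 1.60 min, which shortens the span to 2.40 min and gives 77.1 %. The slowest rung is the tanks, where m is one over (one plus τ/θ) for mean residence time τ: zeta gives 65.1 % and beta 56.3 %.

The forecast chose delta, with 62 % for eta, 24 % for beta, 76 % for delta and 47 % for zeta, lower than this reckoning in both tanks, and held that “partner stays scarce early, so triple product forms late”. The flask gives delta first, with 78.5 % for delta, 64.7 % for eta, 63.7 % for zeta and 55.7 % for beta, whose share stays above one half.

    triple product ⇌ isomer of the product (K = 0.990, k = 0.00560 /s)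
    coupling partner + mono adduct → bis adduct (k = 1.20 /M/s)
    substrate + coupling partner → mono adduct (k = 2.50 /M/s)
    coupling partner + bis adduct ⇌ triple product (K = 510 /M, k = 2.60 /M/s)

The same θ is carried to delta read later, at 6.0 min. The span grows to 4.40 min, and the memory rule puts the share at 68.2 %, down from the 77.1 % reckoned for delta at 4.0 min. That flask gives 63.9 %, lower than the rule's figure by 4.3 percentage points, with 7.72 % of triple product at that reading.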